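**Plan**

- Numbering (halimane): ring A = C1–C5, C10 with C1=C10, and C4 carries C18 (ester) and C19 (methyl). Ring B = C5–C10, with C17 on C8, and C9 carries C20 (methyl) and the chain C11–C16 (oxygen on C15).
- Enabling feature: C6 and C9 of ring B both sit on the C5–C10 edge of ring A. A carboxyl on C9 (the later C20 methyl) and an oxygen on C6 therefore close a six-membered lactone, and C6–C7–C8 can be an allyl unit, so ring B is the [3,3] product of that lactone enolate.
- Retrosynthesis: cut C15–OAc; return C20 to CO2H and add C6=C7; cut C8–C9 (retro Ireland–Claisen, reopening the temporary lactone O–C6/C20(=O)–C9); cut C9–C11 (enolate alkylation); cut C2–C3 and C4–C5 of ring A (Diels–Alder); cut C5=C10 (enyne metathesis) and the ester.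
- Forward order: lactone ring, then ring A, then the chain at C9, then ring B by ring-contracting rearrangement (last ring, lactone cleaved in the same step), then removal of the helpers (C6=C7, C20 oxidation level).
- Stereochemistry: the only external source is the carbinol carbon C6 (kinetic resolution). It steers C5 and C4 in the Diels–Alder reaction (anti face, formyl endo), then sets C8 and C9 by suprafacial transfer through a boat transition state with the E-propenyl group, and is destroyed. The 13E geometry comes from carboalumination.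

Key step: step 11

Assumption: racemic (4E)-hexa-1,4-dien-3-ol is taken as purchasable; it is otherwise the adduct of vinylmagnesium bromide and (E)-but-2-enal.

**Step 1**
Reactants: 1 (4E)-hexa-1,4-dien-3-ol (racemic)
Product: 2 (3R,4E)-hexa-1,4-dien-3-ol (recovered enantiomer)
Conditions: Ti(OiPr)4 (10 mol%), L-(+)-diisopropyl tartrate (15 mol%), t-BuOOH (0.6 equiv), 4 Å molecular sieves, CH2Cl2, −20 °C, stopped a little beyond half conversion
Reagents that add atoms: none
Why: Sharpless kinetic resolution, in which the (S)-alcohol should be epoxidised faster at its E-propenyl group with the L-(+)-tartrate, so that the (R)-alcohol is left behind; the stereocentre is selected, not created.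

**Step 2**
Reactants: 2 (3R,4E)-hexa-1,4-dien-3-ol; 3 but-3-ynoic acid
Product: 4 (3R,4E)-hexa-1,4-dien-3-yl but-3-ynoate
Conditions: DCC, DMAP (5 mol%), CH2Cl2, −20 → 0 °C
Reagents that add atoms: none
Why: Steglich esterification at low temperature with little DMAP should acylate the allylic alcohol without touching its stereocentre and before the acid isomerises to the allenoate.

**Step 3**
Reactants: 4 (3R,4E)-hexa-1,4-dien-3-yl but-3-ynoate
Product: 5 (6S)-4-ethenyl-6-[(1E)-prop-1-en-1-yl]-3,6-dihydro-2H-pyran-2-one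
Conditions: second-generation Grubbs catalyst RuCl2(=CHPh)(PCy3)(H2IMes) (5 mol%), CH2Cl2 (high dilution), 40 °C
Reagents that add atoms: none
Why: Ring-closing enyne metathesis in the exo mode should start at the terminal vinyl group rather than the internal propenyl group and give the six-membered lactone with the C5=C10/C1=C2 diene; C6 is untouched (its descriptor changes only by priority).

**Step 4**
Reactants: 5 (6S)-4-ethenyl-6-[(1E)-prop-1-en-1-yl]-3,6-dihydro-2H-pyran-2-one; 6 methyl 2-(hydroxymethyl)prop-2-enoate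
Product: 8 methyl (1S,8S,8aS)-8-formyl-3-oxo-1-[(1E)-prop-1-en-1-yl]-3,4,6,7,8,8a-hexahydro-1H-isochromene-8-carboxylate, via methyl 2-formylprop-2-enoate 7 (not isolated)
Conditions: 6, Dess–Martin periodinane, CH2Cl2, 0 °C; then 5, ZnCl2 (1 equiv), CH2Cl2/Et2O, −40 → 0 °C
Reagents that add atoms: none
Why: Dess–Martin oxidation unmasks the 2-methylene-1,3-dicarbonyl dienophile 7, which should add to the semicyclic diene in a Diels–Alder reaction with the regiochemistry of 1-vinylcyclohexenes (its CH2 to C2, the quaternary carbon C4 to C5), on the face anti to the propenyl group on C6 (sets C5) and with the smaller, more Lewis-basic formyl group endo (sets C4 with CHO cis to C6 and CO2Me cis to H5), as 2-alkoxycarbonyl enones react with the ketone carbonyl endo.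

**Step 5**
Reactants: 8 methyl (1S,8S,8aS)-8-formyl-3-oxo-1-[(1E)-prop-1-en-1-yl]-3,4,6,7,8,8a-hexahydro-1H-isochromene-8-carboxylate
Product: 10 methyl (1S,8S,8aS)-8-methyl-3-oxo-1-[(1E)-prop-1-en-1-yl]-3,4,6,7,8,8a-hexahydro-1H-isochromene-8-carboxylate, via tosylhydrazone 9 (not isolated)
Conditions: TsNHNH2, THF, rt; catecholborane, CHCl3, 0 °C; NaOAc·3H2O, 60 °C
Reagents that add atoms: none
Why: Caglioti-type reduction of the aldehyde tosylhydrazone (hydride addition, loss of sulfinate and of N2) should turn the non-enolisable formyl group into the C19 methyl under conditions that leave both esters, the alkenes and C4 untouched.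

**Step 6**
Reactants: 11 tert-butyl(but-3-yn-1-yloxy)dimethylsilane
Product: 14 (2E)-5-{[tert-butyl(dimethyl)silyl]oxy}-3-methylpent-2-en-1-ol, via alkenyl(dimethyl)alane 12 (not isolated), via lithium alkenylalanate 13 (not isolated)
Conditions: Me3Al, Cp2ZrCl2 (0.25 equiv), CH2Cl2, 0 °C → rt; n-BuLi, THF, −78 °C; (CH2O)n, −78 °C → rt
Reagents that add atoms: trimethylaluminium, C[Al](C)C; paraformaldehyde (as formaldehyde), C=O
Why: Negishi zirconium-catalysed carboalumination adds methyl and aluminium syn across the terminal alkyne, and hydroxymethylation of the derived alanate with retention should give the E-trisubstituted allylic alcohol.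

**Step 7**
Reactants: 14 (2E)-5-{[tert-butyl(dimethyl)silyl]oxy}-3-methylpent-2-en-1-ol
Product: 15 (3E)-1-{[tert-butyl(dimethyl)silyl]oxy}-5-{[tert-butyl(diphenyl)silyl]oxy}-3-methylpent-3-ene
Conditions: TBDPSCl, imidazole, DMF, rt
Reagents that add atoms: tert-butyl(chloro)diphenylsilane, CC(C)(C)[Si](Cl)(c1ccccc1)c1ccccc1
Why: Standard silylation puts on the allylic oxygen a group that survives the enolate, hydride and acid steps ahead and is more acid-stable than the TBS ether.

**Step 8**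
Reactants: 15 (3E)-1-{[tert-butyl(dimethyl)silyl]oxy}-5-{[tert-butyl(diphenyl)silyl]oxy}-3-methylpent-3-ene
Product: 16 (3E)-5-{[tert-butyl(diphenyl)silyl]oxy}-3-methylpent-3-en-1-ol
Conditions: PPTS (cat.), EtOH, 40 °C
Reagents that add atoms: none
Why: Mild acid-catalysed solvolysis should remove the primary TBS ether selectively, the TBDPS ether being far less labile to acid.

**Step 9**
Reactants: 16 (3E)-5-{[tert-butyl(diphenyl)silyl]oxy}-3-methylpent-3-en-1-ol
Product: 17 tert-butyl{[(2E)-5-iodo-3-methylpent-2-en-1-yl]oxy}diphenylsilane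
Conditions: I2, PPh3, imidazole, CH2Cl2, 0 °C
Reagents that add atoms: iodine, II
Why: Appel-type iodination of the primary homoallylic alcohol should proceed by SN2 displacement of the alkoxyphosphonium ion without touching the alkene geometry.

**Step 10**
Reactants: 10 methyl (1S,8S,8aS)-8-methyl-3-oxo-1-[(1E)-prop-1-en-1-yl]-3,4,6,7,8,8a-hexahydro-1H-isochromene-8-carboxylate; 17 tert-butyl{[(2E)-5-iodo-3-methylpent-2-en-1-yl]oxy}diphenylsilane
Product: 18 methyl (1S,4RS,8S,8aS)-4-[(3E)-5-{[tert-butyl(diphenyl)silyl]oxy}-3-methylpent-3-en-1-yl]-8-methyl-3-oxo-1-[(1E)-prop-1-en-1-yl]-3,4,6,7,8,8a-hexahydro-1H-isochromene-8-carboxylate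
Conditions: LDA, THF, −78 °C; then 17, DMPU, −78 → −30 °C
Reagents that add atoms: none
Why: Enolate alkylation, in which the only acidic hydrogens (C9, α to the lactone and allylic) give a dienolate that should alkylate at its α-carbon with the primary iodide; the C9 configuration is irrelevant because it is erased in step 11.

**Step 11**
Reactants: 18 methyl (1S,4RS,8S,8aS)-4-[(3E)-5-{[tert-butyl(diphenyl)silyl]oxy}-3-methylpent-3-en-1-yl]-8-methyl-3-oxo-1-[(1E)-prop-1-en-1-yl]-3,4,6,7,8,8a-hexahydro-1H-isochromene-8-carboxylate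
Product: 21 (1R,2R,4aS,5S)-1-[(3E)-5-{[tert-butyl(diphenyl)silyl]oxy}-3-methylpent-3-en-1-yl]-5-(methoxycarbonyl)-2,5-dimethyl-1,2,4a,5,6,7-hexahydronaphthalene-1-carboxylic acid, via silyl ketene acetal 19 (not isolated), via trimethylsilyl ester 20 (not isolated)
Conditions: LDA, TMSCl/Et3N, THF, −78 °C → rt; toluene, 100 °C; 1 M HCl (work-up)
Reagents that add atoms: none
Why: Deprotonation at C9 and O-silylation give the endocyclic ketene acetal 19, whose O–C20=C9 unit and the C6–C7=C8 allyl unit should undergo a concerted, suprafacial [3,3]-sigmatropic shift that forms C8–C9 and breaks C6–O. The closest known reaction type is the Ireland–Claisen rearrangement of silyl ketene acetals of 6-alkenyl δ-lactones (lactone-to-carbocycle ring contraction, as also known for 6-alkenyl-1,4-dioxan-2-ones), which must pass through a boat transition state because the C5–C10 edge ties C6 to C9. Ring B (C5–C6–C7–C8–C9–C10) is closed as the carbocycle complementary to the lactone, formally a 6-(enolexo)-endo-trig attack of C9 on C8, while the temporary lactone ring opens to the C20 carboxyl and leaves C6=C7. C9 is controlled by C6, since the allyl unit can reach only the lactone face that carries the propenyl group, so that after contraction C11 lies cis to H5 and the carboxyl trans to it; C8 is controlled by the E geometry of the propenyl group, which in the boat places C17 cis to the carboxyl carbon. The step needs complete chirality transfer with C5 and the C1=C10 position left alone; the ring-enforced boat, the fixed ketene-acetal geometry and the absence of a leaving group β or vinylogously β to C9 should secure this.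

**Step 12**
Reactants: 21 (1R,2R,4aS,5S)-1-[(3E)-5-{[tert-butyl(diphenyl)silyl]oxy}-3-methylpent-3-en-1-yl]-5-(methoxycarbonyl)-2,5-dimethyl-1,2,4a,5,6,7-hexahydronaphthalene-1-carboxylic acid
Product: 22 (1R,2R,4aS,5S)-1-[(3E)-5-{[tert-butyl(diphenyl)silyl]oxy}-3-methylpent-3-en-1-yl]-5-(methoxycarbonyl)-2,5-dimethyl-1,2,3,4,4a,5,6,7-octahydronaphthalene-1-carboxylic acid
Conditions: 2-nitrobenzenesulfonohydrazide, Et3N, CH2Cl2, rt
Reagents that add atoms: none
Why: Diimide reduction is highly sensitive to alkene substitution and should saturate the cis-disubstituted C6=C7 bond while leaving the trisubstituted C1=C10 and C13=C14 bonds.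

**Step 13**
Reactants: 22 (1R,2R,4aS,5S)-1-[(3E)-5-{[tert-butyl(diphenyl)silyl]oxy}-3-methylpent-3-en-1-yl]-5-(methoxycarbonyl)-2,5-dimethyl-1,2,3,4,4a,5,6,7-octahydronaphthalene-1-carboxylic acid
Product: 24 methyl (1S,5R,6R,8aS)-5-[(3E)-5-{[tert-butyl(diphenyl)silyl]oxy}-3-methylpent-3-en-1-yl]-5-formyl-1,6-dimethyl-1,2,3,5,6,7,8,8a-octahydronaphthalene-1-carboxylate, via acid chloride 23 (not isolated)
Conditions: 1-chloro-N,N,2-trimethylprop-1-en-1-amine, CH2Cl2, 0 °C → rt; LiAlH(OtBu)3, THF, −78 °C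
Reagents that add atoms: none
Why: Neutral acid chloride formation followed by reduction with LiAlH(OtBu)3 should stop at the hindered aldehyde and spare the C18 methyl ester, the acid chloride having no α-hydrogen through which to form a ketene.

**Step 14**
Reactants: 24 methyl (1S,5R,6R,8aS)-5-[(3E)-5-{[tert-butyl(diphenyl)silyl]oxy}-3-methylpent-3-en-1-yl]-5-formyl-1,6-dimethyl-1,2,3,5,6,7,8,8a-octahydronaphthalene-1-carboxylate
Product: 26 methyl (1S,5S,6R,8aS)-5-[(3E)-5-{[tert-butyl(diphenyl)silyl]oxy}-3-methylpent-3-en-1-yl]-1,5,6-trimethyl-1,2,3,5,6,7,8,8a-octahydronaphthalene-1-carboxylate, via tosylhydrazone 25 (not isolated)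
Conditions: TsNHNH2, EtOH, 60 °C; catecholborane, CHCl3, 0 °C; NaOAc·3H2O, 60 °C
Reagents that add atoms: none
Why: Caglioti-type tosylhydrazone reduction, as in step 5, should convert the C20 aldehyde into the C20 methyl without touching the ester or the alkenes; the diazene is homoallylic, not allylic, so no alkene transposition is expected.

**Step 15**
Reactants: 26 methyl (1S,5S,6R,8aS)-5-[(3E)-5-{[tert-butyl(diphenyl)silyl]oxy}-3-methylpent-3-en-1-yl]-1,5,6-trimethyl-1,2,3,5,6,7,8,8a-octahydronaphthalene-1-carboxylate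
Product: 28 methyl (1S,5S,6R,8aS)-5-[(3E)-5-(acetyloxy)-3-methylpent-3-en-1-yl]-1,5,6-trimethyl-1,2,3,5,6,7,8,8a-octahydronaphthalene-1-carboxylate, via allylic alcohol 27 (not isolated)
Conditions: TBAF, THF, 0 °C → rt; then Ac2O, DMAP (cat.), rt
Reagents that add atoms: acetic anhydride, CC(=O)OC(C)=O
Why: Fluoride desilylation followed by acetylation of the liberated primary allylic alkoxide in the same flask should give the acetate without allylic transposition or change at any stereocentre.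

**Compound list**

1 | (4E)-hexa-1,4-dien-3-ol (racemic) | C=CC(O)/C=C/C | starting material
2 | (3R,4E)-hexa-1,4-dien-3-ol | C=C[C@@H](O)/C=C/C | intermediate
3 | but-3-ynoic acid | C#CCC(=O)O | starting material
4 | (3R,4E)-hexa-1,4-dien-3-yl but-3-ynoate | C#CCC(=O)O[C@H](C=C)/C=C/C | intermediate
5 | (6S)-4-ethenyl-6-[(1E)-prop-1-en-1-yl]-3,6-dihydro-2H-pyran-2-one | C=CC1=C[C@H](/C=C/C)OC(=O)C1 | intermediate
6 | methyl 2-(hydroxymethyl)prop-2-enoate | COC(=O)C(=C)CO | starting material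
7 | methyl 2-formylprop-2-enoate | COC(=O)C(=C)C=O | intermediate
8 | methyl (1S,8S,8aS)-8-formyl-3-oxo-1-[(1E)-prop-1-en-1-yl]-3,4,6,7,8,8a-hexahydro-1H-isochromene-8-carboxylate | COC(=O)[C@@]1(C=O)CCC=C2[C@@H]1[C@H](/C=C/C)OC(=O)C2 | intermediate
9 | N-tosylhydrazone of 8 (E at C=N) | COC(=O)[C@@]1(/C=N/NS(=O)(=O)c3ccc(C)cc3)CCC=C2[C@@H]1[C@H](/C=C/C)OC(=O)C2 | intermediate
10 | methyl (1S,8S,8aS)-8-methyl-3-oxo-1-[(1E)-prop-1-en-1-yl]-3,4,6,7,8,8a-hexahydro-1H-isochromene-8-carboxylate | COC(=O)[C@@]1(C)CCC=C2[C@@H]1[C@H](/C=C/C)OC(=O)C2 | intermediate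
11 | tert-butyl(but-3-yn-1-yloxy)dimethylsilane | C#CCCO[Si](C)(C)C(C)(C)C | starting material
12 | [(1E)-4-{[tert-butyl(dimethyl)silyl]oxy}-2-methylbut-1-en-1-yl]dimethylalane | C[Al](C)/C=C(\C)CCO[Si](C)(C)C(C)(C)C | intermediate
13 | lithium butyl[(1E)-4-{[tert-butyl(dimethyl)silyl]oxy}-2-methylbut-1-en-1-yl]dimethylalanate | [Li+].CCCC[Al-](C)(C)/C=C(\C)CCO[Si](C)(C)C(C)(C)C | intermediate
14 | (2E)-5-{[tert-butyl(dimethyl)silyl]oxy}-3-methylpent-2-en-1-ol | OC/C=C(\C)CCO[Si](C)(C)C(C)(C)C | intermediate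
15 | (3E)-1-{[tert-butyl(dimethyl)silyl]oxy}-5-{[tert-butyl(diphenyl)silyl]oxy}-3-methylpent-3-ene | CC(C)(C)[Si](C)(C)OCC/C(C)=C/CO[Si](c1ccccc1)(c1ccccc1)C(C)(C)C | intermediate
16 | (3E)-5-{[tert-butyl(diphenyl)silyl]oxy}-3-methylpent-3-en-1-ol | OCC/C(C)=C/CO[Si](c1ccccc1)(c1ccccc1)C(C)(C)C | intermediate
17 | tert-butyl{[(2E)-5-iodo-3-methylpent-2-en-1-yl]oxy}diphenylsilane | ICC/C(C)=C/CO[Si](c1ccccc1)(c1ccccc1)C(C)(C)C | intermediate
18 | methyl (1S,4RS,8S,8aS)-4-[(3E)-5-{[tert-butyl(diphenyl)silyl]oxy}-3-methylpent-3-en-1-yl]-8-methyl-3-oxo-1-[(1E)-prop-1-en-1-yl]-3,4,6,7,8,8a-hexahydro-1H-isochromene-8-carboxylate | COC(=O)[C@@]1(C)CCC=C2[C@@H]1[C@H](/C=C/C)OC(=O)C2CC/C(C)=C/CO[Si](c1ccccc1)(c1ccccc1)C(C)(C)C | intermediate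
19 | methyl (1S,8S,8aS)-4-[(3E)-5-{[tert-butyl(diphenyl)silyl]oxy}-3-methylpent-3-en-1-yl]-8-methyl-1-[(1E)-prop-1-en-1-yl]-3-[(trimethylsilyl)oxy]-6,7,8,8a-tetrahydro-1H-isochromene-8-carboxylate | COC(=O)[C@@]1(C)CCC=C2[C@@H]1[C@H](/C=C/C)OC(O[Si](C)(C)C)=C2CC/C(C)=C/CO[Si](c1ccccc1)(c1ccccc1)C(C)(C)C | intermediate
20 | trimethylsilyl ester of 21 | COC(=O)[C@@]1(C)CCC=C2[C@@H]1C=C[C@@H](C)[C@]2(C(=O)O[Si](C)(C)C)CC/C(C)=C/CO[Si](c1ccccc1)(c1ccccc1)C(C)(C)C | intermediate
21 | (1R,2R,4aS,5S)-1-[(3E)-5-{[tert-butyl(diphenyl)silyl]oxy}-3-methylpent-3-en-1-yl]-5-(methoxycarbonyl)-2,5-dimethyl-1,2,4a,5,6,7-hexahydronaphthalene-1-carboxylic acid | COC(=O)[C@@]1(C)CCC=C2[C@@H]1C=C[C@@H](C)[C@]2(C(=O)O)CC/C(C)=C/CO[Si](c1ccccc1)(c1ccccc1)C(C)(C)C | intermediate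
22 | (1R,2R,4aS,5S)-1-[(3E)-5-{[tert-butyl(diphenyl)silyl]oxy}-3-methylpent-3-en-1-yl]-5-(methoxycarbonyl)-2,5-dimethyl-1,2,3,4,4a,5,6,7-octahydronaphthalene-1-carboxylic acid | COC(=O)[C@@]1(C)CCC=C2[C@@H]1CC[C@@H](C)[C@]2(C(=O)O)CC/C(C)=C/CO[Si](c1ccccc1)(c1ccccc1)C(C)(C)C | intermediate
23 | acid chloride of 22 | COC(=O)[C@@]1(C)CCC=C2[C@@H]1CC[C@@H](C)[C@]2(C(Cl)=O)CC/C(C)=C/CO[Si](c1ccccc1)(c1ccccc1)C(C)(C)C | intermediate
24 | methyl (1S,5R,6R,8aS)-5-[(3E)-5-{[tert-butyl(diphenyl)silyl]oxy}-3-methylpent-3-en-1-yl]-5-formyl-1,6-dimethyl-1,2,3,5,6,7,8,8a-octahydronaphthalene-1-carboxylate | COC(=O)[C@@]1(C)CCC=C2[C@@H]1CC[C@@H](C)[C@]2(C=O)CC/C(C)=C/CO[Si](c1ccccc1)(c1ccccc1)C(C)(C)C | intermediate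
25 | N-tosylhydrazone of 24 (E at C=N) | COC(=O)[C@@]1(C)CCC=C2[C@@H]1CC[C@@H](C)[C@]2(/C=N/NS(=O)(=O)c3ccc(C)cc3)CC/C(C)=C/CO[Si](c1ccccc1)(c1ccccc1)C(C)(C)C | intermediate
26 | methyl (1S,5S,6R,8aS)-5-[(3E)-5-{[tert-butyl(diphenyl)silyl]oxy}-3-methylpent-3-en-1-yl]-1,5,6-trimethyl-1,2,3,5,6,7,8,8a-octahydronaphthalene-1-carboxylate | COC(=O)[C@@]1(C)CCC=C2[C@@H]1CC[C@@H](C)[C@]2(C)CC/C(C)=C/CO[Si](c1ccccc1)(c1ccccc1)C(C)(C)C | intermediate
27 | methyl (1S,5S,6R,8aS)-5-[(3E)-5-hydroxy-3-methylpent-3-en-1-yl]-1,5,6-trimethyl-1,2,3,5,6,7,8,8a-octahydronaphthalene-1-carboxylate | COC(=O)[C@@]1(C)CCC=C2[C@@H]1CC[C@@H](C)[C@]2(C)CC/C(C)=C/CO | intermediate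
28 | methyl (1S,5S,6R,8aS)-5-[(3E)-5-(acetyloxy)-3-methylpent-3-en-1-yl]-1,5,6-trimethyl-1,2,3,5,6,7,8,8a-octahydronaphthalene-1-carboxylate | COC(=O)[C@@]1(C)CCC=C2[C@@H]1CC[C@@H](C)[C@]2(C)CC/C(C)=C/COC(C)=O | target

**Totals**

Total step count: 15. Longest linear sequence: 11 steps (steps 1–5 and 10–15).

**Steps most likely to fail**

Step 4. The formyl acrylate may oligomerise or dimerise by hetero-Diels–Alder reaction before it is trapped, the ester may compete with the formyl group for the endo position (wrong C4 configuration), or the Lewis acid may ionise the doubly allylic C6–O bond. The fallback sets out from 5 and comes back at 10, and uses a stable dienophile whose only carbonyl group is the formyl group. 2-Methylidenepropane-1,3-diol is monosilylated (NaH, TBSCl, THF) to 2-({[tert-butyl(dimethyl)silyl]oxy}methyl)prop-2-en-1-ol F1 and oxidised (MnO2, CH2Cl2) to 2-({[tert-butyl(dimethyl)silyl]oxy}methyl)prop-2-enal F2. Cycloaddition with 5 (Me2AlCl, CH2Cl2, −78 °C), formyl endo and anti to the propenyl group, should give (1S,8R,8aS)-8-({[tert-butyl(dimethyl)silyl]oxy}methyl)-3-oxo-1-[(1E)-prop-1-en-1-yl]-3,4,6,7,8,8a-hexahydro-1H-isochromene-8-carbaldehyde F3. The formyl group is reduced to the C19 methyl under the conditions of step 5 to give (1S,8S,8aS)-8-({[tert-butyl(dimethyl)silyl]oxy}methyl)-8-methyl-1-[(1E)-prop-1-en-1-yl]-1,4,6,7,8,8a-hexahydro-3H-isochromen-3-one F4. Jones oxidation (CrO3, H2SO4, acetone, 0 °C) removes the silyl group and oxidises C18 to (1S,8S,8aS)-8-methyl-3-oxo-1-[(1E)-prop-1-en-1-yl]-3,4,6,7,8,8a-hexahydro-1H-isochromene-8-carboxylic acid F5, and TMSCHN2 (MeOH/toluene) gives 10.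

Step 11. Enolisation at the fully substituted C9 may be slow, or the boat transition state that joins a quaternary to a tertiary carbon may be too congested, so that the ketene acetal decomposes or returns 18. The fallback sets out from 10 and comes back at 21; it closes ring B before the chain is attached. The unsubstituted lactone 10 is rearranged under the conditions of step 11 to (1R,2R,4aS,5S)-5-(methoxycarbonyl)-2,5-dimethyl-1,2,4a,5,6,7-hexahydronaphthalene-1-carboxylic acid F6, in which C8 is set as before. The dianion of F6 (LDA, 2.2 equiv, THF/DMPU, −78 → 0 °C) is then alkylated at C9 with iodide 17, the chain entering anti to the neighbouring C8 methyl group, which is the configuration of 21.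

Step 14. Hydrazone formation or hydride delivery at the neopentyl C20, flanked by C8, C10 and C11, may be incomplete. The fallback sets out from 24 and comes back at 26, and removes the oxygen by substitution and reduction. NaBH4 (MeOH, 0 °C) gives methyl (1S,5R,6R,8aS)-5-[(3E)-5-{[tert-butyl(diphenyl)silyl]oxy}-3-methylpent-3-en-1-yl]-5-(hydroxymethyl)-1,6-dimethyl-1,2,3,5,6,7,8,8a-octahydronaphthalene-1-carboxylate F7. MsCl and Et3N (CH2Cl2, 0 °C) give the corresponding methanesulfonate, methyl (1S,5R,6R,8aS)-5-[(3E)-5-{[tert-butyl(diphenyl)silyl]oxy}-3-methylpent-3-en-1-yl]-5-{[(methanesulfonyl)oxy]methyl}-1,6-dimethyl-1,2,3,5,6,7,8,8a-octahydronaphthalene-1-carboxylate F8. NaI and Zn dust (DME/HMPA, 105 °C) reduce the sulfonate to the methyl group of 26.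

**Further compounds**

F1 | step 4 | 2-({[tert-butyl(dimethyl)silyl]oxy}methyl)prop-2-en-1-ol | C=C(CO)CO[Si](C)(C)C(C)(C)C
F2 | step 4 | 2-({[tert-butyl(dimethyl)silyl]oxy}methyl)prop-2-enal | C=C(C=O)CO[Si](C)(C)C(C)(C)C
F3 | step 4 | (1S,8R,8aS)-8-({[tert-butyl(dimethyl)silyl]oxy}methyl)-3-oxo-1-[(1E)-prop-1-en-1-yl]-3,4,6,7,8,8a-hexahydro-1H-isochromene-8-carbaldehyde | CC(C)(C)[Si](C)(C)OC[C@@]1(C=O)CCC=C2[C@@H]1[C@H](/C=C/C)OC(=O)C2
F4 | step 4 | (1S,8S,8aS)-8-({[tert-butyl(dimethyl)silyl]oxy}methyl)-8-methyl-1-[(1E)-prop-1-en-1-yl]-1,4,6,7,8,8a-hexahydro-3H-isochromen-3-one | CC(C)(C)[Si](C)(C)OC[C@@]1(C)CCC=C2[C@@H]1[C@H](/C=C/C)OC(=O)C2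
F5 | step 4 | (1S,8S,8aS)-8-methyl-3-oxo-1-[(1E)-prop-1-en-1-yl]-3,4,6,7,8,8a-hexahydro-1H-isochromene-8-carboxylic acid | OC(=O)[C@@]1(C)CCC=C2[C@@H]1[C@H](/C=C/C)OC(=O)C2
F6 | step 11 | (1R,2R,4aS,5S)-5-(methoxycarbonyl)-2,5-dimethyl-1,2,4a,5,6,7-hexahydronaphthalene-1-carboxylic acid | COC(=O)[C@@]1(C)CCC=C2[C@@H]1C=C[C@@H](C)[C@H]2C(=O)O
F7 | step 14 | methyl (1S,5R,6R,8aS)-5-[(3E)-5-{[tert-butyl(diphenyl)silyl]oxy}-3-methylpent-3-en-1-yl]-5-(hydroxymethyl)-1,6-dimethyl-1,2,3,5,6,7,8,8a-octahydronaphthalene-1-carboxylate | COC(=O)[C@@]1(C)CCC=C2[C@@H]1CC[C@@H](C)[C@]2(CO)CC/C(C)=C/CO[Si](c1ccccc1)(c1ccccc1)C(C)(C)C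
F8 | step 14 | methyl (1S,5R,6R,8aS)-5-[(3E)-5-{[tert-butyl(diphenyl)silyl]oxy}-3-methylpent-3-en-1-yl]-5-{[(methanesulfonyl)oxy]methyl}-1,6-dimethyl-1,2,3,5,6,7,8,8a-octahydronaphthalene-1-carboxylate | COC(=O)[C@@]1(C)CCC=C2[C@@H]1CC[C@@H](C)[C@]2(COS(C)(=O)=O)CC/C(C)=C/CO[Si](c1ccccc1)(c1ccccc1)C(C)(C)C
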